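(The readings are calculated with constants of no real substance; the scatter is artificial.)

If each equivalent of X buys a fixed share of the G charged, the gamma run can price the flask, because its Z stands level at 32 % on 2.4 equiv of X.

| flask | G | X | remark | time |
|---|---|---|---|---|
| alpha | 0.10 M | 1.5 equiv | run made earlier |  |
| gamma | 0.10 M | 2.4 equiv | run made earlier |  |
| flask | 0.10 M | 1.10 equiv |  | 50 min |

| alpha: time / min | alpha: Z / % | gamma: time / min | gamma: Z / % |
|---|---|---|---|
| 0.667 | 7 | 0.667 | 6 |
| 1.33 | 10 | 1.33 | 18 |
| 3.00 | 21 | 3.00 | 30 |
| 6.00 | 14 | 6.00 | 32 |
| 12.0 | 14 | 12.0 | 31 |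
| 30.0 | 11 | 30.0 | 32 |
| 60.0 | 13 | 60.0 | 33 |

(scatter of a reading: 2 percentage points)

- at the start none of G is in solution
- a reading or a percentage of Z counts all its forms, free or not

- the moment within 50 min at which there is most Z
- the amount of Z, in percent of the G charged, at that time

That plateau reading, divided by the equivalents charged, is the yield per equivalent, 13.3 % of the G charged. For the alpha run it gives 20.0 %, against a highest reading of 21 %, which lies within the scatter of 2 percentage points, although alpha then sinks to about 13 %.

On 1.10 equiv of X, the yield per equivalent gives 14.7 %, which I take as my estimate of the ceiling for the flask. For a floor I scale gamma's early reading of 18 % at 1.33 min down to the flask's X, which gives 8.25 %. Alpha's fall warns that the flask may turn before it reaches this ceiling, and I have no reckoning for the size of that correction, so I commit to the middle of the bracket, 11.5 %. If I let rise and ceiling both scale with X, the flask's early pace reaches its ceiling at the time gamma's early pace reaches its plateau reading, 2.36 min.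

The forecast says “the maximum should come near” 3.5 min (range 2 min to 7 min), at 13 % (range 9.5 % to 16 %), which is below my ceiling, above my floor and later than my time.

The flask gives 12.1 % at 2.47 min.

    G ⇌ D, rate k1*(cs1 - [D]) while solid is left; crystals form when [D] > cs1 (solubility = 0.0690 M, k = 0.0110 s⁻¹)
    D + X → Z (k = 0.150 M⁻¹ s⁻¹)
    D + Z → E (k = 0.980 M⁻¹ s⁻¹)
    J ⇌ Z, rate k4*(cs4 - [Z]) while solid is left; crystals form when [Z] > cs4 (solubility = 7.00 mM, k = 0.730 s⁻¹)
    2 X → L (k = 0.0190 M⁻¹ s⁻¹)

That is 82.3 % of my ceiling, or 11.0 % per equivalent against the 13.3 % carried over, and at that moment 38.3 % of the G charged already stands as E, where one E counts as two.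

In the neighbouring flask with 2.80 equiv of X, the yield per equivalent gives 37.2 %. The computed result there is 36.9 %, with G as the limiting reagent, of which 0 % is left at the end of that flask.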